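(All runs stem from a simulated flask on assumed constants; the scatter is artificial.)

Give each portion of substrate an age, the time it has spent in the flask, and replace the spread of ages by its mean.

| flask | substrate | reagent | initiator | remark | time |
|---|---|---|---|---|---|
| gamma | 0.43 M | 1.5 equiv | 1 mol% | run made earlier |  |
| beta | 0.43 M | 1.5 equiv | 2 mol% | run made earlier |  |
| cedar | 0.43 M (fed, over 9.60 min) | 1.50 equiv | 1 mol% | a stirred flask in which substrate is dosed at a steady rate over 9.60 min without added volume, worked up at 12 min | 12 min |
| larch | 0.43 M | 1.50 equiv | 1 mol% | a closed flask charged with all of it at once and left for 12 min | 12 min |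
| maple | 0.43 M | 1.50 equiv | 1 mol% | a single well-mixed tank run continuously and read at steady state, 12 min in it on average |  |
| oak | 0.43 M | 1.50 equiv (fed, over 9.60 min) | 1 mol% | all but reagent at the start; reagent goes in evenly over 9.60 min, the run ends at 12 min | 12 min |

- gamma (time / min: target / %, substrate / %): 2.50: 15, 41; 5.00: 21, 13; 8.00: 26, 5; 10.0: 25, 0; 12.0: 22, 0
- beta (time / min: target / %, substrate / %): 0.333: 11, 91; 0.833: 14, 73; 1.50: 14, 52; 2.50: 24, 29; 4.00: 27, 11

(each reading ± 2 percentage points)

- the stated concentrations are those of everything mixed, before any reaction; amounts are the same in each set-up
- the earlier runs were read with a standard deviation of 2 percentage points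
- the feed brings no volume worth counting
- the earlier runs were made in a closed, stirred flask

- the set-up with the highest amount of target at the outlet or at the end, in percent of the substrate put in ("none" if the first two lie within 2 percentage points) (cedar / larch / maple / oak / none)
- amount of target at the outlet or at the end, in percent of the substrate put in, cedar
- amount of target at the outlet or at the end, in percent of the substrate put in, larch
- amount of target at the outlet or at the end, in percent of the substrate put in, maple
- amount of target at the outlet or at the end, in percent of the substrate put in, oak

The gamma run, a closed flask with the charge of larch, reads a target fraction of 26% at 8.00 min and 22% at 12.0 min, so we read 22% for larch. Maple has the same mean age, 12 min, so the same reading serves for it. In cedar the average portion enters at 4.80 min, midway through the dosing, and the run ends at 12 min. Its mean age (the mean residence time) is therefore 7.20 min. Reading gamma at that age, between its points at 5.00 min and 8.00 min, gives 24.7% for cedar. That is 2.7 percentage points above larch, more than the margin of 2 points, so we put cedar ahead of larch and maple. The earlier runs never varied reagent, so this reckoning gives no figure for oak.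

The forecast named none as best, with cedar 22%, larch 22%, maple 17% and oak 23%, and for cedar it said “so I average the batch curve”. The flask gives 28.0% for cedar, 25.0% for larch, 21.3% for maple and 22.0% for oak, so cedar is best.

    initiator → 2 initiating radical (k = 0.00850 min⁻¹)
    substrate + second chain carrier → by-product + first chain carrier (k = 2.50 × 10⁵ L mol⁻¹ s⁻¹)
    substrate + initiating radical → capped initiator + first chain carrier (k = 8.50 × 10⁵ L mol⁻¹ s⁻¹)
    2 first chain carrier → ended chains (k = 3.00 × 10⁷ L mol⁻¹ s⁻¹)
    substrate + target → side product (k = 2.60 L mol⁻¹ min⁻¹)
    reagent + first chain carrier ⇌ target + second chain carrier (K = 0.0700, k = 15000 L mol⁻¹ s⁻¹)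

Cedar stands 3 points above larch, against the 2.7 points that its mean age of 7.20 min gave us. With the slow dosing taken away, cedar falls to 25.0%, so the dosing is one part of its gain over larch. Cedar falls short of the whole charge mainly because of the undoing of target + second chain carrier into reagent + first chain carrier, for without that back step cedar gives 99.8%. Maple's mean age lies 4.80 min above cedar's and equals that of larch, yet maple does not stand level with larch. Its outlet holds 21.3%, where the same run without the back-mixing holds 25.0%.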